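**Plan**

1. Retrosynthesis (core numbered as naphthalen-2(1H)-one; cyclopentane as C1′–C5′, with C1′ quaternary and C3′ the CHBr carbon): the C5 methyl carbinol, the C4a–OH and both C–Br bonds go back to a 3,5-dien-2-one carrying two alkenyl bromides; ring B is cut at C1–C2 and C3–C4 into a ring-A cyclohexene ester and a cyclopentenylacetamide; the cyclopentane is cut at C1′–C5′.
2. Forward: cyclopentane first (steps 1–8), ring A from 2-methylcyclohex-2-enone (steps 9–10), ring B by Claisen acylation, decarboxylation and aldol closure (steps 11–14), then both bromides, the dienone, the trans-diol and the methyl carbinol (steps 15–19).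
3. Enabling feature: C3′ and the ring-B-bearing C1′ are 1,3-cis across the CMe2 carbon C2′, and C1′ carries C3–C2(=O) of ring B. Carried as C3′–O, that oxygen and C2 can be tied into an α,β-unsaturated δ-lactone (O–C2(=O)–C3=C1′–C2′–C3′) whose β-carbon is the future quaternary C1′, so a 2-iodoethyl chain on C3′ (C4′, C5′) closes the five-membered ring by 5-exo radical addition.
4. Stereochemistry: the C3′ carbinol (Ir-catalysed reverse prenylation) is relayed through the lactone to C1′ and then spent; C8a comes from Cu-catalysed asymmetric conjugate vinylation and trans alkylation; C8 and C3′ (Br) from hydrogen delivery to the less hindered faces; C4a from epoxidation anti to the angular methyl; C5 from trans-diaxial opening and equatorial methyl addition.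
5. Centres that are erased later (C3, C4, C4a–H) are carried without control.

Key step: step 5

Assumption: the (R)-SEGPHOS-derived iridium catalyst is taken to give the (3R)-alcohol 3; if it gives the antipode, (S)-SEGPHOS is used instead.

Step 1
Reactants: 1 3-chloropropan-1-ol; 2 3-methylbuta-1,2-diene
Product: 3 (3R)-1-chloro-4,4-dimethylhex-5-en-3-ol
Conditions: [Ir(cod)Cl]2 (2.5 mol %), (R)-SEGPHOS (5 mol %), 4-cyano-3-nitrobenzoic acid (10 mol %), Cs2CO3 (20 mol %), toluene, 60 °C
Reagents that add atoms: none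
Why: Iridium-catalysed transfer-hydrogenative carbonyl reverse prenylation: the alcohol is dehydrogenated in situ, the allene is hydrometalated to a 1,1-dimethylallyl iridium species, and its addition to the transient aldehyde through a closed chair transition state on the chiral catalyst should set the (3R) carbinol centre.

Step 2
Reactants: 3 (3R)-1-chloro-4,4-dimethylhex-5-en-3-ol
Product: 4 (4R)-6-chloro-4-hydroxy-3,3-dimethylhexan-2-one
Conditions: PdCl2 (10 mol %), CuCl, O2 (1 atm), DMF/H2O 7:1, rt
Reagents that add atoms: water, O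
Why: Tsuji–Wacker oxidation of the terminal alkene should give the Markovnikov methyl ketone, and the carbinol centre is not touched.

Step 3
Reactants: 4 (4R)-6-chloro-4-hydroxy-3,3-dimethylhexan-2-one
Product: 6 (6R)-6-(2-chloroethyl)-4,5,5-trimethyl-5,6-dihydro-2H-pyran-2-one, via phosphonoacetate ester 5 (not isolated)
Conditions: (EtO)2P(O)CH2CO2H, N,N'-diisopropylcarbodiimide, DMAP (cat.), CH2Cl2, 0 °C to rt; then LiCl, DBU, MeCN, rt to 50 °C
Reagents that add atoms: diethylphosphonoacetic acid, CCOP(=O)(CC(=O)O)OCC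
Why: Carbodiimide esterification then intramolecular Horner–Wadsworth–Emmons olefination of the methyl ketone closes the six-membered unsaturated lactone; β-elimination of the acyloxy group cannot occur because the carbon between carbinol and ketone is quaternary, and no stereocentre is formed.

Step 4
Reactants: 6 (6R)-6-(2-chloroethyl)-4,5,5-trimethyl-5,6-dihydro-2H-pyran-2-one
Product: 7 (6R)-6-(2-iodoethyl)-4,5,5-trimethyl-5,6-dihydro-2H-pyran-2-one
Conditions: NaI, acetone, reflux
Reagents that add atoms: sodium iodide, [Na+].[I-]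
Why: Finkelstein exchange at the primary carbon, driven by precipitation of NaCl, gives the iodide needed for clean radical generation.

Step 5
Reactants: 7 (6R)-6-(2-iodoethyl)-4,5,5-trimethyl-5,6-dihydro-2H-pyran-2-one
Product: 8 (1R,5R)-5,8,8-trimethyl-2-oxabicyclo[3.2.1]octan-3-one
Conditions: Bu3SnH, AIBN (cat.), benzene (0.01 M), 80 °C, slow addition of the stannane
Reagents that add atoms: none
Why: Tin-mediated iodine abstraction gives a primary alkyl radical that adds to the β-carbon (C4) of the unsaturated lactone, and the resulting α-acyl radical is reduced by Bu3SnH. The closest known reaction type is the tin-hydride-mediated 5-exo radical conjugate cyclization (intramolecular Giese reaction) onto β,β-disubstituted enones and enoates, used to make vicinal quaternary carbons. One ring is closed, the cyclopentane, in the 5-exo-trig mode; 6-endo attack at the α-carbon is disfavoured by polarity and by the stability of the α-carbonyl radical, and the closure is necessarily cis-bridged across C4/C6 of the lactone, giving the 2-oxabicyclo[3.2.1]octan-3-one. The new quaternary stereocentre is controlled by the C6 carbinol centre through the lactone ring: the side chain can only reach the face of the enoate on which it sits, so (6R) gives (5R) and no diastereomer is possible. The step needs cyclization to outrun direct reduction of the primary radical; the electron-poor alkene matched to the nucleophilic radical, the gem-dimethyl group (Thorpe–Ingold effect) and the low stannane concentration should secure this.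

Step 6
Reactants: 8 (1R,5R)-5,8,8-trimethyl-2-oxabicyclo[3.2.1]octan-3-one
Product: 9 2-[(1R,3R)-3-hydroxy-1,2,2-trimethylcyclopentyl]-N-methoxy-N-methylacetamide
Conditions: MeNH(OMe)·HCl, AlMe3, CH2Cl2, 0 °C to rt; aq. potassium sodium tartrate
Reagents that add atoms: N,O-dimethylhydroxylamine hydrochloride, CNOC.Cl
Why: Aluminium-amide aminolysis of the lactone (Weinreb amide formation) opens the bridge without touching either stereocentre and gives an acyl donor that will not over-add.

Step 7
Reactants: 9 2-[(1R,3R)-3-hydroxy-1,2,2-trimethylcyclopentyl]-N-methoxy-N-methylacetamide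
Product: 10 N-methoxy-N-methyl-2-[(1R)-1,2,2-trimethyl-3-oxocyclopentyl]acetamide
Conditions: Dess–Martin periodinane, NaHCO3, CH2Cl2, rt
Reagents that add atoms: none
Why: Dess–Martin oxidation converts the now redundant carbinol into the ketone, and the quaternary centre keeps its absolute configuration.

Step 8
Reactants: 10 N-methoxy-N-methyl-2-[(1R)-1,2,2-trimethyl-3-oxocyclopentyl]acetamide
Product: 12 2-[(1R)-3-bromo-1,2,2-trimethylcyclopent-3-en-1-yl]-N-methoxy-N-methylacetamide, via silyl hydrazone 11 (not isolated)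
Conditions: TBSNHNHTBS, Sc(OTf)3 (1 mol %), 55 °C; then Br2, 2-tert-butyl-1,1,3,3-tetramethylguanidine, CH2Cl2, 0 °C
Reagents that add atoms: bromine, BrBr
Why: Condensation to the N-silyl hydrazone and oxidative bromination (Barton vinyl halide synthesis in its silyl hydrazone form) should give the alkenyl bromide, with the double bond towards the only α-CH2 because the other α-carbon is quaternary.

Step 9
Reactants: 13 2-methylcyclohex-2-en-1-one
Product: 15 tert-butyl 2-[(1S,2S)-2-ethenyl-1-methyl-6-oxocyclohexyl]acetate, via magnesium enolate 14 (not isolated)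
Conditions: CH2=CHMgBr, Cu(OTf)2 (3 mol %), chiral imidazolinium chloride as N-heterocyclic carbene precursor (4 mol %), Et2O, −30 °C; then BrCH2CO2t-Bu, DMPU, −30 to 20 °C
Reagents that add atoms: vinylmagnesium bromide, C=C[Mg]Br; tert-butyl bromoacetate, CC(C)(C)OC(=O)CBr
Why: Copper-catalysed asymmetric conjugate addition of the Grignard reagent to the α-substituted enone followed by alkylation of the regiodefined magnesium enolate: the chiral ligand (antipode chosen for the (2S) vinyl centre) sets the β-carbon, and the electrophile enters trans to the vinyl group so that the quaternary centre (later C8a) is formed as (1S).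

Step 10
Reactants: 15 tert-butyl 2-[(1S,2S)-2-ethenyl-1-methyl-6-oxocyclohexyl]acetate
Product: 16 tert-butyl 2-[(1S,6S)-2-bromo-6-ethenyl-1-methylcyclohex-2-en-1-yl]acetate
Conditions: (PhO)3P, Br2, CH2Cl2, −60 °C; then Et3N and 15, warm to reflux
Reagents that add atoms: bromine, BrBr
Why: Ketone to alkenyl bromide conversion with the triphenyl phosphite–bromine reagent (enol phosphonium and gem-dibromide path); elimination can only occur towards the CH2 side, and no free bromine is present to attack the vinyl group.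

Step 11
Reactants: 16 tert-butyl 2-[(1S,6S)-2-bromo-6-ethenyl-1-methylcyclohex-2-en-1-yl]acetate; 12 2-[(1R)-3-bromo-1,2,2-trimethylcyclopent-3-en-1-yl]-N-methoxy-N-methylacetamide
Product: 17 tert-butyl 2-[(1R,6S)-2-bromo-6-ethenyl-1-methylcyclohex-2-en-1-yl]-4-[(1R)-3-bromo-1,2,2-trimethylcyclopent-3-en-1-yl]-3-oxobutanoate (epimer mixture at C2 of the butanoate)
Conditions: 16, LiN(i-Pr)2, THF, −78 °C; then 12, −78 to −20 °C; aq. NH4Cl
Reagents that add atoms: none
Why: Crossed Claisen-type acylation of the lithium ester enolate by the N-methoxy-N-methylamide, whose chelated tetrahedral intermediate prevents a second addition, joins the two fragments (C1–C2 bond); the new centre at C1 is removed in the next step.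

Step 12
Reactants: 17 tert-butyl 2-[(1R,6S)-2-bromo-6-ethenyl-1-methylcyclohex-2-en-1-yl]-4-[(1R)-3-bromo-1,2,2-trimethylcyclopent-3-en-1-yl]-3-oxobutanoate
Product: 19 1-[(1S,6S)-2-bromo-6-ethenyl-1-methylcyclohex-2-en-1-yl]-3-[(1R)-3-bromo-1,2,2-trimethylcyclopent-3-en-1-yl]propan-2-one, via keto acid 18 (not isolated)
Conditions: CF3CO2H/CH2Cl2 1:4, rt; then toluene, 80 °C
Reagents that add atoms: none
Why: Acidolysis of the tert-butyl ester and thermal decarboxylation of the β-keto acid (six-membered transition state) should leave the ketone with both alkenyl bromides and the vinyl group intact.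

Step 13
Reactants: 19 1-[(1S,6S)-2-bromo-6-ethenyl-1-methylcyclohex-2-en-1-yl]-3-[(1R)-3-bromo-1,2,2-trimethylcyclopent-3-en-1-yl]propan-2-one
Product: 20 (1R,2S)-3-bromo-2-{3-[(1R)-3-bromo-1,2,2-trimethylcyclopent-3-en-1-yl]-2-oxopropyl}-2-methylcyclohex-3-ene-1-carbaldehyde
Conditions: OsO4 (2 mol %), NaIO4, 2,6-lutidine, dioxane/H2O 3:1, rt
Reagents that add atoms: sodium periodate, [Na+].[O-]I(=O)(=O)=O
Why: Lemieux–Johnson oxidative cleavage is expected to take the electron-richer monosubstituted alkene in preference to the two deactivated, trisubstituted bromoalkenes and gives the C4 aldehyde.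

Step 14
Reactants: 20 (1R,2S)-3-bromo-2-{3-[(1R)-3-bromo-1,2,2-trimethylcyclopent-3-en-1-yl]-2-oxopropyl}-2-methylcyclohex-3-ene-1-carbaldehyde
Product: 21 (4aR,8aS)-8-bromo-3-[(1R)-3-bromo-1,2,2-trimethylcyclopent-3-en-1-yl]-4-hydroxy-8a-methyl-3,4,4a,5,6,8a-hexahydronaphthalen-2(1H)-one (C3/C4 epimer mixture)
Conditions: LiN(SiMe3)2, THF, −78 to −40 °C; aq. NH4Cl
Reagents that add atoms: none
Why: Intramolecular aldol addition (6-enolexo-exo-trig) of the ketone enolate formed next to the cyclopentane onto the aldehyde closes ring B; the enolate on the other side could only give a four-membered ring and returns by proton exchange, the centres at C3 and C4 are removed later, and the trans ring fusion is inherited from 15.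

Step 15
Reactants: 21 (4aR,8aS)-8-bromo-3-[(1R)-3-bromo-1,2,2-trimethylcyclopent-3-en-1-yl]-4-hydroxy-8a-methyl-3,4,4a,5,6,8a-hexahydronaphthalen-2(1H)-one
Product: 22 (4aR,8S,8aS)-8-bromo-3-[(1R,3R)-3-bromo-1,2,2-trimethylcyclopentyl]-4-hydroxy-8a-methyloctahydronaphthalen-2(1H)-one (C3/C4 epimer mixture)
Conditions: Mn(dpm)3 (10 mol %), PhSiH3, t-BuOOH, i-PrOH, rt
Reagents that add atoms: none
Why: Metal-hydride hydrogen-atom-transfer hydrogenation of alkenyl halides: H adds to the unsubstituted alkene carbon, and the α-bromoalkyl radical takes the second hydrogen on the less hindered face, at C8 opposite the axial angular methyl (Br equatorial, 8S) and on the cyclopentane opposite the branched ring-B carbon (Br cis to ring B, 3′R), while ketone and alcohol are untouched.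

Step 16
Reactants: 22 (4aR,8S,8aS)-8-bromo-3-[(1R,3R)-3-bromo-1,2,2-trimethylcyclopentyl]-4-hydroxy-8a-methyloctahydronaphthalen-2(1H)-one
Product: 24 (8S,8aS)-8-bromo-3-[(1R,3R)-3-bromo-1,2,2-trimethylcyclopentyl]-8a-methyl-6,7,8,8a-tetrahydronaphthalen-2(1H)-one, via enone 23 (not isolated)
Conditions: p-TsOH·H2O (cat.), chloranil, toluene, 100 °C
Reagents that add atoms: none
Why: Acid-catalysed dehydration of the β-hydroxy ketone gives the conjugated enone, and chloranil then abstracts hydride from C5 of its dienol (γ,δ-dehydrogenation as for 4-en-3-ones); the α′,β′ path is closed by the quaternary C8a, and all epimers at C3, C4 and C4a converge here.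

Step 17
Reactants: 24 (8S,8aS)-8-bromo-3-[(1R,3R)-3-bromo-1,2,2-trimethylcyclopentyl]-8a-methyl-6,7,8,8a-tetrahydronaphthalen-2(1H)-one
Product: 26 (4aR,5R,8S,8aS)-8-bromo-3-[(1R,3R)-3-bromo-1,2,2-trimethylcyclopentyl]-4a,5-dihydroxy-8a-methyl-4a,5,6,7,8,8a-hexahydronaphthalen-2(1H)-one, via epoxide 25 (not isolated)
Conditions: mCPBA, NaHCO3, CH2Cl2, 0 °C; then aq. HClO4, THF, rt
Reagents that add atoms: 3-chloroperbenzoic acid, OOC(=O)c1cccc(Cl)c1; water, O
Why: Peracid epoxidation of the electron-richer γ,δ-double bond from the face opposite the angular methyl and acid-catalysed trans-diaxial opening with water at C5 (Fürst–Plattner rule) should give the 4a-hydroxyl trans to the methyl group and the axial secondary 5-hydroxyl.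

Step 18
Reactants: 26 (4aR,5R,8S,8aS)-8-bromo-3-[(1R,3R)-3-bromo-1,2,2-trimethylcyclopentyl]-4a,5-dihydroxy-8a-methyl-4a,5,6,7,8,8a-hexahydronaphthalen-2(1H)-one
Product: 27 (4aR,8S,8aS)-8-bromo-3-[(1R,3R)-3-bromo-1,2,2-trimethylcyclopentyl]-4a-hydroxy-8a-methyl-4a,7,8,8a-tetrahydronaphthalene-2,5(1H,6H)-dione
Conditions: Dess–Martin periodinane, NaHCO3, CH2Cl2, rt
Reagents that add atoms: none
Why: Dess–Martin oxidation takes the secondary alcohol only and gives the α-hydroxy ketone without disturbing the tertiary alcohol or the enone.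

Step 19
Reactants: 27 (4aR,8S,8aS)-8-bromo-3-[(1R,3R)-3-bromo-1,2,2-trimethylcyclopentyl]-4a-hydroxy-8a-methyl-4a,7,8,8a-tetrahydronaphthalene-2,5(1H,6H)-dione
Product: 28 (4aR,5R,8S,8aS)-8-bromo-3-[(1R,3R)-3-bromo-1,2,2-trimethylcyclopentyl]-4a,5-dihydroxy-5,8a-dimethyl-4a,5,6,7,8,8a-hexahydronaphthalen-2(1H)-one
Conditions: MeMgBr (2.5 equiv), THF, −78 °C; aq. NH4Cl
Reagents that add atoms: methylmagnesium bromide, C[Mg]Br
Why: Chelation-accelerated Grignard addition to the α-alkoxy ketone (magnesium alkoxide of the 4a-hydroxyl) should outpace addition to the hindered enone carbonyl, and the methyl group enters equatorially, on the face opposite the syn-axial angular methyl, to give the axial tertiary alcohol (5R).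

**Compound list**

1 | 3-chloropropan-1-ol | OCCCCl | starting material
2 | 3-methylbuta-1,2-diene | CC(C)=C=C | starting material
3 | (3R)-1-chloro-4,4-dimethylhex-5-en-3-ol | C=CC(C)(C)[C@H](O)CCCl | intermediate
4 | (4R)-6-chloro-4-hydroxy-3,3-dimethylhexan-2-one | CC(=O)C(C)(C)[C@H](O)CCCl | intermediate
5 | (3R)-1-chloro-4,4-dimethyl-5-oxohexan-3-yl 2-(diethoxyphosphoryl)acetate | CC(=O)C(C)(C)[C@H](OC(=O)CP(=O)(OCC)OCC)CCCl | intermediate
6 | (6R)-6-(2-chloroethyl)-4,5,5-trimethyl-5,6-dihydro-2H-pyran-2-one | CC1(C)[C@H](OC(=O)C=C1C)CCCl | intermediate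
7 | (6R)-6-(2-iodoethyl)-4,5,5-trimethyl-5,6-dihydro-2H-pyran-2-one | CC1(C)[C@H](OC(=O)C=C1C)CCI | intermediate
8 | (1R,5R)-5,8,8-trimethyl-2-oxabicyclo[3.2.1]octan-3-one | CC1(C)[C@H]2CC[C@]1(C)CC(=O)O2 | intermediate
9 | 2-[(1R,3R)-3-hydroxy-1,2,2-trimethylcyclopentyl]-N-methoxy-N-methylacetamide | CC1(C)[C@H](O)CC[C@]1(C)CC(=O)N(C)OC | intermediate
10 | N-methoxy-N-methyl-2-[(1R)-1,2,2-trimethyl-3-oxocyclopentyl]acetamide | CC1(C)C(=O)CC[C@]1(C)CC(=O)N(C)OC | intermediate
11 | 2-[(1R)-3-{2-[tert-butyl(dimethyl)silyl]hydrazinylidene}-1,2,2-trimethylcyclopentyl]-N-methoxy-N-methylacetamide | CC1(C)C(=NN[Si](C)(C)C(C)(C)C)CC[C@]1(C)CC(=O)N(C)OC | intermediate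
12 | 2-[(1R)-3-bromo-1,2,2-trimethylcyclopent-3-en-1-yl]-N-methoxy-N-methylacetamide | CC1(C)C(Br)=CC[C@]1(C)CC(=O)N(C)OC | intermediate
13 | 2-methylcyclohex-2-en-1-one | CC1=CCCCC1=O | starting material
14 | bromo{[(3S)-3-ethenyl-2-methylcyclohex-1-en-1-yl]oxy}magnesium | C=C[C@@H]1CCCC(O[Mg]Br)=C1C | intermediate
15 | tert-butyl 2-[(1S,2S)-2-ethenyl-1-methyl-6-oxocyclohexyl]acetate | CC(C)(C)OC(=O)C[C@]1(C)C(=O)CCC[C@H]1C=C | intermediate
16 | tert-butyl 2-[(1S,6S)-2-bromo-6-ethenyl-1-methylcyclohex-2-en-1-yl]acetate | CC(C)(C)OC(=O)C[C@]1(C)C(Br)=CCC[C@H]1C=C | intermediate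
17 | tert-butyl 2-[(1R,6S)-2-bromo-6-ethenyl-1-methylcyclohex-2-en-1-yl]-4-[(1R)-3-bromo-1,2,2-trimethylcyclopent-3-en-1-yl]-3-oxobutanoate (epimers at C2 of the butanoate) | CC1(C)C(Br)=CC[C@]1(C)CC(=O)C(C(=O)OC(C)(C)C)[C@]1(C)C(Br)=CCC[C@H]1C=C | intermediate
18 | 2-[(1R,6S)-2-bromo-6-ethenyl-1-methylcyclohex-2-en-1-yl]-4-[(1R)-3-bromo-1,2,2-trimethylcyclopent-3-en-1-yl]-3-oxobutanoic acid | CC1(C)C(Br)=CC[C@]1(C)CC(=O)C(C(=O)O)[C@]1(C)C(Br)=CCC[C@H]1C=C | intermediate
19 | 1-[(1S,6S)-2-bromo-6-ethenyl-1-methylcyclohex-2-en-1-yl]-3-[(1R)-3-bromo-1,2,2-trimethylcyclopent-3-en-1-yl]propan-2-one | CC1(C)C(Br)=CC[C@]1(C)CC(=O)C[C@]1(C)C(Br)=CCC[C@H]1C=C | intermediate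
20 | (1R,2S)-3-bromo-2-{3-[(1R)-3-bromo-1,2,2-trimethylcyclopent-3-en-1-yl]-2-oxopropyl}-2-methylcyclohex-3-ene-1-carbaldehyde | CC1(C)C(Br)=CC[C@]1(C)CC(=O)C[C@]1(C)C(Br)=CCC[C@H]1C=O | intermediate
21 | (4aR,8aS)-8-bromo-3-[(1R)-3-bromo-1,2,2-trimethylcyclopent-3-en-1-yl]-4-hydroxy-8a-methyl-3,4,4a,5,6,8a-hexahydronaphthalen-2(1H)-one (C3/C4 epimers) | CC1(C)C(Br)=CC[C@]1(C)C1C(O)[C@@H]2CCC=C(Br)[C@@]2(C)CC1=O | intermediate
22 | (4aR,8S,8aS)-8-bromo-3-[(1R,3R)-3-bromo-1,2,2-trimethylcyclopentyl]-4-hydroxy-8a-methyloctahydronaphthalen-2(1H)-one (C3/C4 epimers) | CC1(C)[C@H](Br)CC[C@]1(C)C1C(O)[C@@H]2CCC[C@H](Br)[C@@]2(C)CC1=O | intermediate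
23 | (4aS,8S,8aS)-8-bromo-3-[(1R,3R)-3-bromo-1,2,2-trimethylcyclopentyl]-8a-methyl-4a,5,6,7,8,8a-hexahydronaphthalen-2(1H)-one | CC1(C)[C@H](Br)CC[C@]1(C)C1=C[C@@H]2CCC[C@H](Br)[C@@]2(C)CC1=O | intermediate
24 | (8S,8aS)-8-bromo-3-[(1R,3R)-3-bromo-1,2,2-trimethylcyclopentyl]-8a-methyl-6,7,8,8a-tetrahydronaphthalen-2(1H)-one | CC1(C)[C@H](Br)CC[C@]1(C)C1=CC2=CCC[C@H](Br)[C@@]2(C)CC1=O | intermediate
25 | (4aR,5S,8S,8aS)-8-bromo-3-[(1R,3R)-3-bromo-1,2,2-trimethylcyclopentyl]-4a,5-epoxy-8a-methyl-4a,5,6,7,8,8a-hexahydronaphthalen-2(1H)-one (oxygen trans to the angular methyl) | CC1(C)[C@H](Br)CC[C@]1(C)C1=C[C@]2(O3)[C@@H]3CC[C@H](Br)[C@@]2(C)CC1=O | intermediate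
26 | (4aR,5R,8S,8aS)-8-bromo-3-[(1R,3R)-3-bromo-1,2,2-trimethylcyclopentyl]-4a,5-dihydroxy-8a-methyl-4a,5,6,7,8,8a-hexahydronaphthalen-2(1H)-one | CC1(C)[C@H](Br)CC[C@]1(C)C1=C[C@]2(O)[C@H](O)CC[C@H](Br)[C@@]2(C)CC1=O | intermediate
27 | (4aR,8S,8aS)-8-bromo-3-[(1R,3R)-3-bromo-1,2,2-trimethylcyclopentyl]-4a-hydroxy-8a-methyl-4a,7,8,8a-tetrahydronaphthalene-2,5(1H,6H)-dione | CC1(C)[C@H](Br)CC[C@]1(C)C1=C[C@]2(O)C(=O)CC[C@H](Br)[C@@]2(C)CC1=O | intermediate
28 | (4aR,5R,8S,8aS)-8-bromo-3-[(1R,3R)-3-bromo-1,2,2-trimethylcyclopentyl]-4a,5-dihydroxy-5,8a-dimethyl-4a,5,6,7,8,8a-hexahydronaphthalen-2(1H)-one | CC1(C)[C@H](Br)CC[C@]1(C)C1=C[C@]2(O)[C@](C)(O)CC[C@H](Br)[C@@]2(C)CC1=O | target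

**Step count and weak points**

Total step count: 19. Longest linear sequence: 17 (steps 1–8, then 11–19); steps 9–10 form the second branch.

Steps most likely to fail:

- **Step 15.** Hydrogen delivery to the α-bromoalkyl radical on the cyclopentane may be poorly face-selective, and radical reduction may stop at one bromoalkene or attack the ketone. Fallback: concerted transfer of H2 from diimide (2-nitrobenzenesulfonyl hydrazide, Et3N, CH2Cl2, rt), which adds both hydrogens from the less hindered face without radical intermediates. It sets out from 21 and comes back to the route at 22, with no new compound.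

- **Step 9.** The sp2 Grignard reagent may give low enantio-induction in the conjugate addition, and the magnesium enolate may be quenched by proton transfer instead of being alkylated. Fallback: the chirality is taken from a reagent-controlled ketone reduction instead. It sets out from 13, which is vinylated and alkylated with an achiral copper catalyst (CuI, CH2=CHMgBr; then BrCH2CO2t-Bu) to the racemic trans keto ester tert-butyl 2-(2-ethenyl-1-methyl-6-oxocyclohexyl)acetate F1. Corey–Bakshi–Shibata reduction should turn the two enantiomers into diastereomeric alcohols; tert-butyl 2-[(1S,2S,6S)-2-ethenyl-6-hydroxy-1-methylcyclohexyl]acetate F2 is separated by chromatography and reoxidized with Dess–Martin periodinane, which comes back to the route at 15.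

- **Step 11.** Acylation between two neopentylic partners may be slow, so that proton transfer from the amide to the ester enolate takes over. Fallback: an aldol addition to a less hindered aldehyde, then oxidation. It sets out from 12, which is reduced with i-Bu2AlH at −78 °C to 2-[(1R)-3-bromo-1,2,2-trimethylcyclopent-3-en-1-yl]acetaldehyde F3. Addition of the lithium enolate of 16 gives tert-butyl 2-[(1R,6S)-2-bromo-6-ethenyl-1-methylcyclohex-2-en-1-yl]-4-[(1R)-3-bromo-1,2,2-trimethylcyclopent-3-en-1-yl]-3-hydroxybutanoate F4, and Dess–Martin oxidation comes back to the route at 17.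

Further compounds
F1 | step 9 | tert-butyl 2-(2-ethenyl-1-methyl-6-oxocyclohexyl)acetate, racemic trans isomer | CC(C)(C)OC(=O)CC1(C)C(=O)CCCC1C=C
F2 | step 9 | tert-butyl 2-[(1S,2S,6S)-2-ethenyl-6-hydroxy-1-methylcyclohexyl]acetate | CC(C)(C)OC(=O)C[C@]1(C)[C@@H](O)CCC[C@H]1C=C
F3 | step 11 | 2-[(1R)-3-bromo-1,2,2-trimethylcyclopent-3-en-1-yl]acetaldehyde | CC1(C)C(Br)=CC[C@]1(C)CC=O
F4 | step 11 | tert-butyl 2-[(1R,6S)-2-bromo-6-ethenyl-1-methylcyclohex-2-en-1-yl]-4-[(1R)-3-bromo-1,2,2-trimethylcyclopent-3-en-1-yl]-3-hydroxybutanoate | CC1(C)C(Br)=CC[C@]1(C)CC(O)C(C(=O)OC(C)(C)C)[C@]1(C)C(Br)=CCC[C@H]1C=C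
F0 | step 15 | none | none
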